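The rate constants were chosen freely; what happens was integrated by code.

The vessel was a closed, stirred flask of two phases: carrier shuttled between substrate in the first phase and salt in the second, while added ligand bound fresh carrier.

    spent carrier + salt in the second phase ⇌ fresh carrier + spent salt in the second phase (K1 = 0.36, k1 = 7.3 /M/min)
    substrate + fresh carrier ⇌ product + spent carrier (K2 = 0.29, k2 = 15 /M/min)
    added ligand + fresh carrier ⇌ idle complex, settled at all times (K3 = 2400 /M)

substrate 2.0 M; salt in the second phase 1.80 M; spent carrier 20 mM; added ligand 41 mM; volume of the second phase over the first 1.0

* the form that holds most of the catalyst when 5.0% of the substrate are converted (idle complex / spent carrier / fresh carrier)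
* its share of the catalyst then
* factor on the rate of making product when 5.0% of the substrate are converted if spent carrier is charged twice over
* factor on the rate when 5.0% of the substrate are converted if spent carrier is charged at 2.0 mM instead

I took the ligand step as balanced and reckoned with what it left free. At 5.0% conversion, I set the making of fresh carrier equal to its use, reverse steps counted, and got 1.74 spent carrier per fresh carrier. The ligand charge was twice the catalyst charge, so, counting the catalyst as bound, I took a fraction 51.2% of the ligand as free. Folding these together gave 18.4: this is the idle number, idle complex per working carrier, spent and fresh together. Read directly, it left a working share of 5.15%, with the rest as idle complex, an off-cycle form and no resting state of the round.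

Was one number enough? Not for the doubled charge. There the idle number fell to 0.877, which read directly gave a working share of 53.3%, but so much working carrier frees ligand that the number had counted as bound. With that ligand returned, the working share was 14.4%, lower than the direct reading. The same correction gave 4.93% for the flask as charged and, with 34.2 as idle number, 2.84% at 2.0 mM. I committed to idle complex at 95.1% and to rate factors of 5.84 and 0.0575.

The forecast named idle complex at 95% (93% to 97%), with factors of 5.7 (5 to 6.5) and 0.058 (0.05 to 0.068), holding that “the rate scales with the small free fraction set by the leftover ligand”. Its doubling factor stood lower than mine.

The simulation gave idle complex at 95.0%, with factors of 5.72 and 0.0581.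

At 5.0% conversion the flask as charged held 19.0 idle complex per working carrier, against my idle number of 18.4. At 0.489 h the forward second step alone gave fresh carrier a half-life of 0.026 min and substrate one of 2.1 h, a far shorter time for the carrier. In the flask charged with 2.0 mM, the idle number 34.2 put the working share at 2.84%; at 5.0% conversion that flask held 1.80% spent and 1.04% fresh carrier, 2.84% of the catalyst together.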